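The amber and ochre runs were my starting point. Both used 3 equiv of reagent, and I had to place the best time of a flask with a smaller charge.

| flask | substrate | reagent | remark | time |
|---|---|---|---|---|
| amber | 0.70 mM | 3 equiv | run made earlier |  |
| ochre | 1.1 mM | 3 equiv | run made earlier |  |
| flask | 0.50 mM | 3.00 equiv |  | 12 min |

- amber (time / min: target / %, substrate / %): 0.250: 26.1, 57.5; 0.500: 35.0, 35.9; 1.33: 33.7, 10.5; 2.50: 19.5, 3.0; 6.00: 3.4, 0.4; 12.0: 0.4, 0.1
- ochre (time / min: target / %, substrate / %): 0.250: 33.2, 45.1; 0.500: 38.3, 23.7; 1.33: 26.3, 4.4; 2.50: 10.5, 0.8; 6.00: 0.5, 0.1; 12.0: 0.7, 0.4

(readings scatter by 0.3 percentage points)

1. the best time, 12 min at the latest, for target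
2. the amount of target, in percent of the substrate charged, at that time
3. earliest time at which at least nineteen twentieths of that best amount are there, in min
4. latest time at which they still are, in min

I counted turnovers: the turnover count is minus the natural logarithm of the fraction of substrate left. At fixed equivalents both partners scale with the charge, so the count should follow charge times time. The readings agreed. Amber at 0.500 min over ochre at 0.250 min gave a count ratio of 1.29, and charge times time gave 1.27.

I first took the main step alone, substrate plus reagent to target. Target would then match the substrate lost and show no peak. But ochre at 0.500 min had lost 76.3% of its substrate and held 38.3% target.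

So I added a second step, the loss of target. At 2.50 min ochre held 10.5% and amber 19.5%, less in the run with the larger charge. I took this loss to use reagent too, which puts the peak at a fixed dose. I named the peak dose 1.65 mM·min, the reagent charge times the time of the highest target reading. For this flask that gave 1.10 min.

Then I added the rest. Ochre at 0.250 min already had 21.7% of its charge in neither substrate nor target. I did not reckon how those routes scale with the charge, and I kept 1.10 min as an estimate that does not account for them.

The forecast gave 37.5% at 1.1 min, with a window from 0.72 min to 1.6 min, on the ground that “both runs collapse onto one curve”.

The flask gave 36.5% at 1.04 min, with a window from 0.705 min to 1.50 min.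

    2 substrate → side product B (k = 7.60 /M/s)
    substrate + reagent → target (k = 13.0 /M/s)
    substrate → side product A (k = 0.00290 /s)
    reagent + target → over-reaction product (k = 8.20 /M/s)

By 12 min the flask had taken 10.9 peak doses, and it held 0.734% target. The neighbour with 12.0 equiv of reagent, at the same charge and time, took 43.6. Its best was 42.9%, and it ended with 0% target. Substrate was the limiting reagent there, with 0% left against 85% of the reagent, and over-reaction product held 91.8%.

(The runs come from a simulation with made-up constants, noise included.)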